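The numbers in the tables are calculated on assumed constants; noise was put on by code.

- West, your one earlier run, turned over 63.3 mM of starting material in 30.0 h, counting the mean of starting material lost and target made, and that is most of its 0.070 M of reagent.

the same everywhere: free catalyst 0.50 mM
- west: starting material 0.092 M; reagent 0.070 M; run made earlier
- ash: starting material 0.025 M; reagent 0.0700 M; time 30 h
- oak: starting material 0.20 M; reagent 0.0700 M; time 30 h
- elm: starting material 0.30 M; reagent 0.0700 M; time 30 h
- alder: starting material 0.15 M; reagent 0.0700 M; time 30 h
- larch: starting material 0.10 M; reagent 0.0700 M; time 30 h

west run (percent of the starting material charged)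

| time / h | target / % | starting material / % |
|---|---|---|
| 6.00 | 19.0 | 79.1 |
| 12.0 | 35.4 | 61.1 |
| 20.0 | 50.9 | 41.4 |
| 25.0 | 57.7 | 32.6 |
| 30.0 | 62.9 | 25.2 |

(readings scatter by 0.3 percentage points)

- percent here means starting material units held: one side product counts as two
- candidate steps: starting material + target -> side product; starting material + catalyst intermediate B -> catalyst intermediate C; catalyst intermediate A -> catalyst intermediate B; catalyst intermediate D <-> free catalyst + target; reagent + free catalyst -> catalyst intermediate A; catalyst intermediate C <-> catalyst intermediate D

1. all flasks from highest to lowest amount of target, in percent of the starting material charged, at 30 h (ash / oak / elm / alder / larch)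
2. the same order at 6.0 h (ash / oak / elm / alder / larch)
3. the amount of target, in percent of the starting material charged of the flask you put first, at 30 h
4. the amount of target, in percent of the starting material charged of the flask you put last, at 30 h

- Each turn of the candidate cycle takes one reagent and one starting material and gives one target. The bench rule is therefore the reagent ceiling, the charged ratio [reagent]/[starting material] read as a percentage of target, with reagent as the limiting reagent. For elm the reagent ceiling is 23.3%.
- West has a ceiling of 76.1% and read 62.9%, which is 82.7% of it. Using that mean share, I reckon larch at 57.9% and elm at 19.3%.
- Elm should fall below that figure, because west's missing 11.9% goes with the product of starting material and target, and elm's charge is 3.26 times west's.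
- The rule stops where the ratio passes 1. Ash has 2.80 equivalents of reagent, so its ceiling is the starting material itself.
- Ash needs 0.025 M of turnover, less than west managed. Scaling west's missing share by charge on the same mean curve, I reckon ash at 96.8%.
- At 6.0 h no ceiling binds yet. West had made 17.5 mM of target, and a similar amount over a larger charge keeps the same order.
- The forecast gave ash > larch > alder > oak > elm at 30 h and ash > larch > alder > oak > elm at 6.0 h, with the top at 80% (72% to 86%) and the lowest at 13% (10% to 17%), both at 30 h. For the flasks with more starting material its ground was that “Reagent caps turnover at 70 mM”. Its top lies below my reckoning for ash.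

    starting material + target → side product (k = 0.119 L mol⁻¹ h⁻¹)
    starting material + catalyst intermediate B → catalyst intermediate C (k = 392 L mol⁻¹ h⁻¹)
    catalyst intermediate A → catalyst intermediate B (k = 31.8 h⁻¹)
    catalyst intermediate D ⇌ free catalyst + target (K = 0.213 M, k = 19.5 h⁻¹)
    reagent + free catalyst → catalyst intermediate A (k = 520 L mol⁻¹ h⁻¹)
    catalyst intermediate C ⇌ catalyst intermediate D (K = 3.23, k = 1220 h⁻¹)

- The order comes out as ash > larch > alder > oak > elm at 30 h and ash > larch > alder > oak > elm at 6.0 h, and ash gives 96.9%, with 0.982% of its starting material left and 2.09% as side product at 30.0 h. Elm gives 13.7%, below its ceiling of 23.3%, with 3.80% of its reagent left. Elm's neighbour, charged with 0.12 M of starting material, has a ceiling of 58.3% and gives 47.1% of target, with 14.1% as side product.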